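**Plan**
- The retrosynthesis first removes the N-mesyl group and the C3–Br bond (late electrophilic bromination of the one open pyrrole carbon), then cuts N1–C2 of the pyrrole ring.
- Enabling feature: C2 of the pyrrole ring carries both N1 and a bromine, which is the oxidation level of the CBr2 carbon of a 1,1-dibromoalkene. One vinylic bromine leaves and the other stays as C2–Br.
- The C2=C3 unit is cut back by a dibromo-olefination to 4,5-dibromo-2-nitrobenzaldehyde, which comes from 3,4-dibromotoluene by nitration and methyl-to-formyl conversion.
- Forward: the benzene ring is bought with both aryl bromines; steps 1–5 build the side chain; the pyrrole ring is the only ring formed (step 6); C3–Br and the free N–H follow (steps 7–8).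
- The target has no stereocentre, so only regio- and chemoselectivity have to be controlled.

Key step: step 6

Assumption: nitration of 3,4-dibromotoluene is taken to follow the pattern of 3,4-dichlorotoluene and to give mainly the 6-nitro isomer, which is purified by recrystallisation.

**Step 1**
Reactants: 1 3,4-dibromotoluene
Product: 2 4,5-dibromo-2-nitrotoluene (1,2-dibromo-4-methyl-5-nitrobenzene)
Conditions: fuming HNO3, conc. H2SO4, 0 °C → rt; recrystallisation from EtOH
Reagents that add atoms: nitric acid, O[N+](=O)[O-]
Why: Electrophilic aromatic nitration in mixed acid should enter C6, the one position that is both ortho to the methyl group and para to the C3 bromine, whereas C2 is flanked on both sides and C5 is activated only by an ortho bromine.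

**Step 2**
Reactants: 2 4,5-dibromo-2-nitrotoluene; 3 N,N-dimethylformamide dimethyl acetal
Product: 5 4,5-dibromo-2-nitrobenzaldehyde, via enamine 4 (not isolated)
Conditions: DMF-DMA, DMF, 130 °C; concentrate; then NaIO4, THF/H2O, rt
Reagents that add atoms: sodium periodate, [Na+].[O-]I(=O)(=O)=O (aldehyde oxygen); N,N-dimethylformamide dimethyl acetal 3, COC(OC)N(C)C (its carbon and nitrogen reach only intermediate 4)
Why: The ortho-nitro group acidifies the methyl protons enough for condensation with the formamide acetal (the enamine stage of the Leimgruber–Batcho indole synthesis), and periodate then cleaves the electron-rich enamine C=C oxidatively to the aldehyde and DMF without touching the nitro group or the aryl bromides.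

**Step 3**
Reactants: 5 4,5-dibromo-2-nitrobenzaldehyde; 6 carbon tetrabromide
Product: 7 1,2-dibromo-4-(2,2-dibromovinyl)-5-nitrobenzene
Conditions: CBr4, PPh3, CH2Cl2, 0 °C
Reagents that add atoms: carbon tetrabromide 6, BrC(Br)(Br)Br
Why: Ramirez dibromo-olefination (first stage of the Corey–Fuchs sequence), in which the ylide Ph3P=CBr2 formed from CBr4 and PPh3 undergoes a Wittig reaction with the electron-poor aldehyde at 0 °C, where the nitro group and the aryl bromides are inert.

**Step 4**
Reactants: 7 1,2-dibromo-4-(2,2-dibromovinyl)-5-nitrobenzene
Product: 8 4,5-dibromo-2-(2,2-dibromovinyl)aniline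
Conditions: Fe powder, AcOH, EtOH, 80 °C
Reagents that add atoms: none
Why: Béchamp-type reduction with iron in acetic acid reduces the nitro group by electron transfer and, unlike catalytic hydrogenation, should leave the aryl bromides and the 1,1-dibromoalkene intact, as is usual for 2-nitro-β,β-dibromostyrenes.

**Step 5**
Reactants: 8 4,5-dibromo-2-(2,2-dibromovinyl)aniline; 9 methanesulfonyl chloride
Product: 10 N-[4,5-dibromo-2-(2,2-dibromovinyl)phenyl]methanesulfonamide
Conditions: MsCl, pyridine, CH2Cl2, 0 °C → rt
Reagents that add atoms: methanesulfonyl chloride 9, CS(=O)(=O)Cl
Why: N-Sulfonylation of the aniline with pyridine as a mild base should stop at the mono-sulfonamide, because the first mesyl group strongly lowers the nucleophilicity of nitrogen, and it installs the acidic N–H that the ring closure needs.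

**Step 6**
Reactants: 10 N-[4,5-dibromo-2-(2,2-dibromovinyl)phenyl]methanesulfonamide
Product: 12 2,5,6-tribromo-1-(methylsulfonyl)-1H-indole, via bromoalkyne 11 (not isolated)
Conditions: Cs2CO3, DMF, 80 °C, Ar (no transition metal)
Reagents that add atoms: none
Why: Carbonate deprotonates the sulfonamide and removes HBr from the dibromoalkene by anti-elimination to give bromoalkyne 11; the nitrogen anion then adds to the bromine-bearing alkyne carbon and the resulting C3 vinyl anion is protonated by hydrogen carbonate (a direct addition–elimination at the CBr2 carbon would converge on the same product). The closest known reaction type is the base-promoted, transition-metal-free cyclisation of N-sulfonyl 2-(2,2-dibromovinyl)anilines to 2-bromoindoles. The pyrrole ring closes in the 5-endo-dig mode through N1–C2 bond formation, the alternative 4-exo attack at the aryl-bearing carbon being excluded by strain. No stereocentre is formed. The step needs chemoselectivity among four C–Br bonds: only the vinylic pair has a β-hydrogen, so only one of those two bromines can be lost, and the survivor ends up on the carbon that becomes C2. Because neither palladium nor copper is present, the two aryl bromides and the new C2–Br are not activated, and the two ring bromines should help by acidifying the sulfonamide and making the alkyne more electrophilic.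

**Step 7**
Reactants: 12 2,5,6-tribromo-1-(methylsulfonyl)-1H-indole
Product: 13 2,3,5,6-tetrabromo-1-(methylsulfonyl)-1H-indole
Conditions: Br2, NaOAc, AcOH/CH2Cl2, rt, dark
Reagents that add atoms: bromine, BrBr
Why: Electrophilic aromatic bromination should occur at C3, the enamide β-carbon and the only unsubstituted pyrrole position, which stays the most nucleophilic site because the benzene ring is deactivated by two bromines and the N-sulfonyl group, while acetate buffers the HBr formed.

**Step 8**
Reactants: 13 2,3,5,6-tetrabromo-1-(methylsulfonyl)-1H-indole
Product: 14 2,3,5,6-tetrabromo-1H-indole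
Conditions: NaOH (2 M aq), 1,4-dioxane, 50 °C; then NH4Cl (aq)
Reagents that add atoms: none
Why: Base-mediated N-desulfonylation, in which hydroxide attacks the sulfonyl sulfur (or removes an α-proton to expel sulfene) and releases the tetrabromoindolide, a well-stabilised leaving group, under conditions too mild to displace any C–Br bond.

**Compound list**
1 | 3,4-dibromotoluene | Cc1ccc(Br)c(Br)c1 | starting material
2 | 4,5-dibromo-2-nitrotoluene | Cc1cc(Br)c(Br)cc1[N+](=O)[O-] | intermediate
3 | N,N-dimethylformamide dimethyl acetal | COC(OC)N(C)C | starting material
4 | (E)-2-(4,5-dibromo-2-nitrophenyl)-N,N-dimethylethenamine | CN(C)/C=C/c1cc(Br)c(Br)cc1[N+](=O)[O-] | intermediate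
5 | 4,5-dibromo-2-nitrobenzaldehyde | O=Cc1cc(Br)c(Br)cc1[N+](=O)[O-] | intermediate
6 | carbon tetrabromide | BrC(Br)(Br)Br | starting material
7 | 1,2-dibromo-4-(2,2-dibromovinyl)-5-nitrobenzene | BrC(Br)=Cc1cc(Br)c(Br)cc1[N+](=O)[O-] | intermediate
8 | 4,5-dibromo-2-(2,2-dibromovinyl)aniline | Nc1cc(Br)c(Br)cc1C=C(Br)Br | intermediate
9 | methanesulfonyl chloride | CS(=O)(=O)Cl | starting material
10 | N-[4,5-dibromo-2-(2,2-dibromovinyl)phenyl]methanesulfonamide | CS(=O)(=O)Nc1cc(Br)c(Br)cc1C=C(Br)Br | intermediate
11 | N-[4,5-dibromo-2-(bromoethynyl)phenyl]methanesulfonamide | CS(=O)(=O)Nc1cc(Br)c(Br)cc1C#CBr | intermediate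
12 | 2,5,6-tribromo-1-(methylsulfonyl)-1H-indole | CS(=O)(=O)n1c(Br)cc2cc(Br)c(Br)cc21 | intermediate
13 | 2,3,5,6-tetrabromo-1-(methylsulfonyl)-1H-indole | CS(=O)(=O)n1c(Br)c(Br)c2cc(Br)c(Br)cc21 | intermediate
14 | 2,3,5,6-tetrabromo-1H-indole | Brc1cc2[nH]c(Br)c(Br)c2cc1Br | target

**Step count**
Total steps: 8. Longest linear sequence: 8 steps (1 → 14).

**Steps most likely to fail**

Step 2. The condensation of the doubly brominated nitrotoluene with the formamide acetal may be slow. At the temperature it needs, dimethylamine or methoxide set free in the flask may displace the bromine para to the nitro group, and the periodate cleavage may run on to the acid. The fallback sets out from 2 and avoids the enamine altogether. Wohl–Ziegler benzylic bromination (NBS, AIBN, PhCF3, reflux, stopped before the dibromide builds up) should give 4,5-dibromo-2-nitrobenzyl bromide F1. Kornblum-type oxidation of F1 with N-methylmorpholine N-oxide (MeCN, 4 Å molecular sieves, rt) should then deliver the aldehyde, and the route is rejoined at 5.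

Step 7. The N-sulfonyl tribromoindole is strongly deactivated, so bromination at C3 may stall, and forcing it may cost positional control or lead to acid-induced bromine migration. The fallback sets out from 12 and reverses the order of the last two operations. The mesyl group is removed first (NaOH aq, 1,4-dioxane, 50 °C) to give 2,5,6-tribromo-1H-indole F2. The free indole is far more nucleophilic at C3 and should be brominated with one equivalent of NBS (DMF, −20 → 0 °C, dark), and the route is rejoined at 14.

Step 6. Bromoalkyne 11 may be consumed between molecules (nitrogen of one molecule adding to the alkyne of another, or attack at bromine that gives the terminal alkyne) faster than it closes, or the mesyl group may be lost in hot carbonate. The fallback sets out from 10 and replaces elimination–addition by a copper-catalysed intramolecular Ullmann–Goldberg N-vinylation (CuI, copper monoiodide, catalytic, K3PO4, THF, 80 °C). The copper amidate should insert into the vinylic C–Br bond cis to the ring and form N1–C2 by reductive elimination without a free bromoalkyne, the intramolecular five-membered closure being much faster than any coupling at the aryl bromides. The route is rejoined at 12 and no compound outside the list is made (F0).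

**Further compounds**
F1 | step 2 | 4,5-dibromo-2-nitrobenzyl bromide (1,2-dibromo-4-(bromomethyl)-5-nitrobenzene) | BrCc1cc(Br)c(Br)cc1[N+](=O)[O-]
F2 | step 7 | 2,5,6-tribromo-1H-indole | Brc1cc2[nH]c(Br)cc2cc1Br
F0 | step 6 | none | none
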